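**Retrosynthetic overview**
- Target ⇐ its tert-butyl ester (acidolysis). The esters go on one at a time: C5 acetate first, C3 6-methylheptanoate by Mitsunobu inversion of a cis-3,4-diol, C4 tiglate last.
- cis-Diol ⇐ anti dihydroxylation of the distal alkene of tert-butyl (S)-5-acetoxycyclohexa-1,3-diene-1-carboxylate ⇐ base-induced opening of a 4,5-epoxycyclohexene ester.
- Epoxy enoate ⇐ enol triflate / Pd–formate deoxygenation of an epoxy β-keto ester.
- Key step: the only carbocycle, the six-membered ring, is formed by an enantioselective desymmetrising one-carbon ring expansion (1,2-shift with loss of N2) of meso-3,4-epoxycyclopentanone with tert-butyl diazoacetate. The epoxy ketone comes from cyclopent-3-enone.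
- 6-Methylheptanoic acid ⇐ 3-methylbutyl Grignard + β-propiolactone. Ring order: epoxide on the five-ring → six-ring by expansion → epoxide opened.

Assumption: all numbered starting materials are catalogue chemicals; the tert-butyl group of the diazoacetate is carried only as the carboxyl protecting group.

**Route**

Step 1
Reactants: 1 cyclopent-3-en-1-one
Product: 2 (1R,5S)-6-oxabicyclo[3.1.0]hexan-3-one (meso cis-3,4-epoxycyclopentanone)
Conditions: mCPBA (1.1 equiv), CH2Cl2, 0 °C → rt
Reagents that add atoms: 3-chloroperoxybenzoic acid (mCPBA), OOC(=O)c1cccc(Cl)c1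
Why: Prilezhaev epoxidation of the isolated cis-alkene is much faster than Baeyer–Villiger oxidation of the ketone, and the product is a meso cis-epoxide, so no stereochemical issue arises.

Step 2
Reactants: 2 (1R,5S)-6-oxabicyclo[3.1.0]hexan-3-one; 3 tert-butyl diazoacetate
Product: 4 tert-butyl (1S,6R)-4-hydroxy-7-oxabicyclo[4.1.0]hept-3-ene-3-carboxylate (enol form of the β-keto ester)
Conditions: Sc(OTf)3 (10 mol %), chiral N,N'-dioxide ligand (pipecolic acid-derived bis(2,6-diisopropylanilide), 11 mol %), 4 Å MS, CH2Cl2, −40 °C, slow addition of 3 (1.2 equiv)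
Reagents that add atoms: none
Why: Proposed new method: catalytic enantioselective desymmetrising one-carbon ring expansion of a meso cyclopentanone with an α-unsubstituted diazoacetate – the Sc(III)/N,N'-dioxide complex activates the ketone, 3 adds to the carbonyl carbon from the face anti to the epoxide, and in the β-oxido diazonium the chiral pocket holds the ester in one rotamer so that only one of the two enantiotopic CH2–C(=O) bonds (the CH2 next to the (S)-epoxide carbon) is antiperiplanar to N2+ and undergoes the 1,2-shift, which forms the six-membered ring and fixes the absolute configuration of the two epoxide carbons (later C4/C5), while the new C1 centre is erased by enolisation, which also blocks a second homologation; the ligand antipode that gives (1S,6R) is chosen by screening; closest known reaction type: Lewis-acid-promoted Tiffeneau–Demjanov-type homologation of cyclopentanones with diazoacetates and chiral-Lewis-acid desymmetrising ring expansions of 4-substituted cyclohexanones with α-alkyl diazo esters.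

Step 3
Reactants: 4 tert-butyl (1S,6R)-4-hydroxy-7-oxabicyclo[4.1.0]hept-3-ene-3-carboxylate
Product: 5 tert-butyl (1S,6R)-4-(trifluoromethylsulfonyloxy)-7-oxabicyclo[4.1.0]hept-3-ene-3-carboxylate
Conditions: Tf2O (1.1 equiv), iPr2NEt (1.5 equiv), CH2Cl2, −78 °C
Reagents that add atoms: triflic anhydride, O=S(=O)(OS(=O)(=O)C(F)(F)F)C(F)(F)F
Why: Enol triflate formation by O-sulfonylation of the fully enolised β-keto ester at low temperature; the hindered amine does not touch the epoxide and no stereocentre is involved.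

Step 4
Reactants: 5 tert-butyl (1S,6R)-4-(trifluoromethylsulfonyloxy)-7-oxabicyclo[4.1.0]hept-3-ene-3-carboxylate
Product: 6 tert-butyl (1S,6R)-7-oxabicyclo[4.1.0]hept-3-ene-3-carboxylate
Conditions: Pd(OAc)2 (5 mol %), PPh3 (10 mol %), HCO2H (2 equiv), Bu3N (3 equiv), DMF, 50 °C
Reagents that add atoms: none
Why: Pd(0)/formate hydrogenolysis of a vinyl triflate (oxidative addition, formate exchange, decarboxylation, reductive elimination) replaces C–OTf by C–H, and the non-allylic epoxide is inert to Pd(0).

Step 5
Reactants: 6 tert-butyl (1S,6R)-7-oxabicyclo[4.1.0]hept-3-ene-3-carboxylate; 7 acetic anhydride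
Product: 9 tert-butyl (5S)-5-acetoxycyclohexa-1,3-diene-1-carboxylate, via (5S)-5-hydroxy dienoate 8 (not isolated)
Conditions: DBU (1.1 equiv), CH2Cl2, 0 °C → rt; then pyridine, Ac2O (1.5 equiv), DMAP (cat.), 0 °C
Reagents that add atoms: none
Why: Vinylogous E1cB epoxide opening – DBU removes the γ-proton at C3 and the C4–O bond breaks, so the C5–O bond keeps its (S) configuration – followed by in-flask O-acetylation under mild base, which avoids isolating the aromatisation-prone dienol.

Step 6
Reactants: 9 tert-butyl (5S)-5-acetoxycyclohexa-1,3-diene-1-carboxylate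
Product: 10 tert-butyl (3S,4S,5S)-5-acetoxy-3,4-dihydroxycyclohex-1-ene-1-carboxylate
Conditions: OsO4 (2 mol %), NMO (1.2 equiv), acetone/H2O 8:1, 0 °C
Reagents that add atoms: N-methylmorpholine N-oxide, C[N+]1([O-])CCOCC1; water, O
Why: Upjohn dihydroxylation – OsO4 attacks the more electron-rich distal alkene rather than the ester-conjugated one, and adds syn from the face anti to the allylic acetate (Kishi's rule), which sets the C4–O bond trans to C5–OAc and gives the cis-3,4-diol.

Step 7
Reactants: 11 1-bromo-3-methylbutane; 12 β-propiolactone (oxetan-2-one)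
Product: 14 6-methylheptanoic acid, via 3-methylbutylmagnesium bromide 13 (not isolated)
Conditions: Mg, THF, 40 °C; then CuBr·SMe2 (3 mol %), 12, THF, −30 → 0 °C; aq. HCl
Reagents that add atoms: none
Why: Copper-catalysed SN2 alkyl–oxygen opening of β-propiolactone by the Grignard reagent at the β-CH2 gives the three-carbon-extended carboxylic acid directly.

Step 8
Reactants: 10 tert-butyl (3S,4S,5S)-5-acetoxy-3,4-dihydroxycyclohex-1-ene-1-carboxylate; 14 6-methylheptanoic acid
Product: 15 tert-butyl (3R,4R,5S)-5-acetoxy-4-hydroxy-3-(6-methylheptanoyloxy)cyclohex-1-ene-1-carboxylate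
Conditions: PPh3 (1.5 equiv), DIAD (1.5 equiv), 14 (1.3 equiv), THF, 0 °C → rt
Reagents that add atoms: none
Why: Mitsunobu esterification – the carboxylate displaces the oxyphosphonium at the allylic, less hindered C3 with clean inversion (3S → 3R, now trans to 4-OH), while the cis 4-OH cannot close an epoxide and C4, flanked by two oxygenated carbons, is not attacked.

Step 9
Reactants: 15 tert-butyl (3R,4R,5S)-5-acetoxy-4-hydroxy-3-(6-methylheptanoyloxy)cyclohex-1-ene-1-carboxylate; 16 tigloyl chloride ((E)-2-methylbut-2-enoyl chloride)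
Product: 17 tert-butyl (3R,4R,5S)-5-acetoxy-3-(6-methylheptanoyloxy)-4-[(E)-2-methylbut-2-enoyloxy]cyclohex-1-ene-1-carboxylate
Conditions: 16 (1.5 equiv), pyridine, DMAP (10 mol %), CH2Cl2, 0 °C → rt
Reagents that add atoms: none
Why: DMAP-catalysed acylation of the remaining secondary alcohol with an acid chloride; pyridine instead of a trialkylamine avoids vinylketene formation and deconjugation, so the E geometry and all stereocentres are retained.

Step 10
Reactants: 17 tert-butyl (3R,4R,5S)-5-acetoxy-3-(6-methylheptanoyloxy)-4-[(E)-2-methylbut-2-enoyloxy]cyclohex-1-ene-1-carboxylate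
Product: 18 (3R,4R,5S)-5-acetoxy-3-(6-methylheptanoyloxy)-4-[(E)-2-methylbut-2-enoyloxy]cyclohex-1-ene-1-carboxylic acid
Conditions: TFA/CH2Cl2 1:4, 0 °C → rt
Reagents that add atoms: none
Why: Acidolysis of the tert-butyl ester (E1 loss of isobutene) leaves the three other esters intact, since ionisation of the allylic C3 ester is disfavoured by the conjugated carboxyl group.

**Compound list**
1 | cyclopent-3-en-1-one | O=C1CC=CC1 | starting material
2 | (1R,5S)-6-oxabicyclo[3.1.0]hexan-3-one (meso) | O=C1C[C@H]2O[C@H]2C1 | intermediate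
3 | tert-butyl diazoacetate | CC(C)(C)OC(=O)C=[N+]=[N-] | starting material
4 | tert-butyl (1S,6R)-4-hydroxy-7-oxabicyclo[4.1.0]hept-3-ene-3-carboxylate (enol of the β-keto ester) | CC(C)(C)OC(=O)C1=C(O)C[C@H]2O[C@H]2C1 | intermediate
5 | tert-butyl (1S,6R)-4-(trifluoromethylsulfonyloxy)-7-oxabicyclo[4.1.0]hept-3-ene-3-carboxylate | CC(C)(C)OC(=O)C1=C(OS(=O)(=O)C(F)(F)F)C[C@H]2O[C@H]2C1 | intermediate
6 | tert-butyl (1S,6R)-7-oxabicyclo[4.1.0]hept-3-ene-3-carboxylate | CC(C)(C)OC(=O)C1=CC[C@H]2O[C@H]2C1 | intermediate
7 | acetic anhydride | CC(=O)OC(C)=O | starting material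
8 | tert-butyl (5S)-5-hydroxycyclohexa-1,3-diene-1-carboxylate | O[C@H]1CC(C(=O)OC(C)(C)C)=CC=C1 | intermediate (not isolated)
9 | tert-butyl (5S)-5-acetoxycyclohexa-1,3-diene-1-carboxylate | CC(=O)O[C@H]1CC(C(=O)OC(C)(C)C)=CC=C1 | intermediate
10 | tert-butyl (3S,4S,5S)-5-acetoxy-3,4-dihydroxycyclohex-1-ene-1-carboxylate | O[C@@H]1[C@@H](OC(C)=O)CC(C(=O)OC(C)(C)C)=C[C@@H]1O | intermediate
11 | 1-bromo-3-methylbutane | CC(C)CCBr | starting material
12 | β-propiolactone (oxetan-2-one) | O=C1CCO1 | starting material
13 | 3-methylbutylmagnesium bromide | CC(C)CC[Mg]Br | intermediate (not isolated)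
14 | 6-methylheptanoic acid | CC(C)CCCCC(=O)O | intermediate
15 | tert-butyl (3R,4R,5S)-5-acetoxy-4-hydroxy-3-(6-methylheptanoyloxy)cyclohex-1-ene-1-carboxylate | O[C@@H]1[C@@H](OC(C)=O)CC(C(=O)OC(C)(C)C)=C[C@H]1OC(=O)CCCCC(C)C | intermediate
16 | tigloyl chloride, (E)-2-methylbut-2-enoyl chloride | C/C=C(\C)C(Cl)=O | starting material
17 | tert-butyl (3R,4R,5S)-5-acetoxy-3-(6-methylheptanoyloxy)-4-[(E)-2-methylbut-2-enoyloxy]cyclohex-1-ene-1-carboxylate | C/C=C(\C)C(=O)O[C@@H]1[C@@H](OC(C)=O)CC(C(=O)OC(C)(C)C)=C[C@H]1OC(=O)CCCCC(C)C | intermediate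
18 | (3R,4R,5S)-5-acetoxy-3-(6-methylheptanoyloxy)-4-[(E)-2-methylbut-2-enoyloxy]cyclohex-1-ene-1-carboxylic acid | C/C=C(\C)C(=O)O[C@@H]1[C@@H](OC(C)=O)CC(C(=O)O)=C[C@H]1OC(=O)CCCCC(C)C | target

**Step count**
Total: 10 steps. Longest linear sequence: 9 steps (steps 1–6 and 8–10); step 7 is a one-step side branch.

**Three steps most likely to fail**

Step 2 (the proposed new ring expansion). Enantioselectivity of the desymmetrisation is untested, and the Lewis acid may open or eliminate the β,γ-epoxy ketone. The fallback uses only known chemistry. It sets out from 1 without epoxidation. BF3·OEt2-promoted ring expansion of 1 with 3 (CH2Cl2, −78 °C) gives tert-butyl 2-hydroxycyclohexa-1,4-diene-1-carboxylate F1. Tf2O/iPr2NEt converts it into tert-butyl 2-(trifluoromethylsulfonyloxy)cyclohexa-1,4-diene-1-carboxylate F2, and Pd/formate reduction gives tert-butyl cyclohexa-1,4-diene-1-carboxylate F3. mCPBA epoxidises the isolated 4,5-alkene to racemic tert-butyl 7-oxabicyclo[4.1.0]hept-3-ene-3-carboxylate F4, which DBU opens to racemic tert-butyl 5-hydroxycyclohexa-1,3-diene-1-carboxylate F5. Lipase-catalysed kinetic resolution (Burkholderia cepacia lipase, vinyl acetate, MTBE, about 50 % conversion) then separates the enantiomers. If the (S)-alcohol is acetylated faster, as Kazlauskas' rule predicts when the ester-bearing arm is the large group, 9 forms directly and tert-butyl (5R)-5-hydroxycyclohexa-1,3-diene-1-carboxylate F6 is left behind. If the lipase instead forms tert-butyl (5R)-5-acetoxycyclohexa-1,3-diene-1-carboxylate F7, the recovered (S)-alcohol 8 is acetylated with 7/pyridine. Either way the route is rejoined at 9.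

Step 8 (regioselective Mitsunobu inversion at C3 with an aliphatic acid beside a free 4-OH). Possible problems are a sluggish reaction, attack at C4, or elimination. The fallback sets out from 9 and replaces steps 6 and 8. Epoxidation of the distal alkene with dimethyldioxirane (acetone, 0 °C) anti to the acetate gives tert-butyl (1S,5S,6R)-5-acetoxy-7-oxabicyclo[4.1.0]hept-2-ene-3-carboxylate F8. Its allylic C3–O bond is opened with inversion by caesium 6-methylheptanoate buffered with 14 (DMF, 50 °C), which gives the trans-3-acyloxy-4-ol directly. The route is rejoined at 15.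

Step 9 (tigloylation of the 4-OH flanked by two acyloxy groups). Possible problems are slow acylation, 1,2-acyl migration under DMAP, and deconjugation of the acid chloride. The fallback sets out from 15 and builds the tiglate in place. DIC/DMAP coupling with 2-(diethoxyphosphoryl)propanoic acid gives tert-butyl (3R,4R,5S)-5-acetoxy-4-[2-(diethoxyphosphoryl)propanoyloxy]-3-(6-methylheptanoyloxy)cyclohex-1-ene-1-carboxylate F9. Masamune–Roush Horner–Wadsworth–Emmons olefination with acetaldehyde (LiCl, iPr2NEt, MeCN, 0 °C) then forms the (E)-2-methylbut-2-enoate. The route is rejoined at 17.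

**Further compounds**
F1 | step 2 | tert-butyl 2-hydroxycyclohexa-1,4-diene-1-carboxylate (enol of tert-butyl 2-oxocyclohex-4-ene-1-carboxylate) | CC(C)(C)OC(=O)C1=C(O)CC=CC1
F2 | step 2 | tert-butyl 2-(trifluoromethylsulfonyloxy)cyclohexa-1,4-diene-1-carboxylate | CC(C)(C)OC(=O)C1=C(OS(=O)(=O)C(F)(F)F)CC=CC1
F3 | step 2 | tert-butyl cyclohexa-1,4-diene-1-carboxylate | CC(C)(C)OC(=O)C1=CCC=CC1
F4 | step 2 | racemic tert-butyl 7-oxabicyclo[4.1.0]hept-3-ene-3-carboxylate (cis-fused epoxide) | CC(C)(C)OC(=O)C1=CCC2OC2C1
F5 | step 2 | racemic tert-butyl 5-hydroxycyclohexa-1,3-diene-1-carboxylate | CC(C)(C)OC(=O)C1=CC=CC(O)C1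
F6 | step 2 | tert-butyl (5R)-5-hydroxycyclohexa-1,3-diene-1-carboxylate | O[C@@H]1CC(C(=O)OC(C)(C)C)=CC=C1
F7 | step 2 | tert-butyl (5R)-5-acetoxycyclohexa-1,3-diene-1-carboxylate | CC(=O)O[C@@H]1CC(C(=O)OC(C)(C)C)=CC=C1
F8 | step 8 | tert-butyl (1S,5S,6R)-5-acetoxy-7-oxabicyclo[4.1.0]hept-2-ene-3-carboxylate | CC(C)(C)OC(=O)C1=C[C@@H]2O[C@@H]2[C@@H](OC(C)=O)C1
F9 | step 9 | tert-butyl (3R,4R,5S)-5-acetoxy-4-[2-(diethoxyphosphoryl)propanoyloxy]-3-(6-methylheptanoyloxy)cyclohex-1-ene-1-carboxylate (both epimers at the phosphonate carbon) | CCOP(=O)(OCC)C(C)C(=O)O[C@@H]1[C@@H](OC(C)=O)CC(C(=O)OC(C)(C)C)=C[C@H]1OC(=O)CCCCC(C)C
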